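The constants of this flask are not equally worth knowing well, so we sort them before reckoning anything.

    G ⇌ L, rate k1*(csat - [L]) (k1 = 0.22 s⁻¹, csat = 70 mM)
    J + L → J.L (k2 = 0.11 M⁻¹ s⁻¹)
    J → E (k3 = 0.0026 s⁻¹)
    L → Z (k4 = 0.023 s⁻¹)
    J.L → Q (k5 = 1.5 × 10⁻⁴ s⁻¹)

J 2.0 M; G 70 mM (held); time 4.0 min

- how much J.L there is at 4.0 min, in percent of the J charged
- the change that raises the amount of J.L at 4.0 min, in percent of the J charged most ("none" if none brings more than 2 percentage points) (teal / violet / none)
- amount of J.L at 4.0 min, in percent of the J charged, after violet

Hardly any J.L goes to Q even if it stands for the whole 4.0 min, so the constant 1.5 × 10⁻⁴ s⁻¹ of J.L → Q need not be sharp, and the constant 0.023 s⁻¹ of L → Z is smaller than the transfer coefficient 0.22 s⁻¹ beside which it is summed, so it need not be either. The others must be good. L relaxes within 4.55 s, far shorter than the run, so it sits in a quasi-steady state: cL is the transfer coefficient times the saturation concentration, divided by the sum of that coefficient, 0.023 s⁻¹ and the capture constant times cJ. At full charge the capture term 0.220 s⁻¹ equals the transfer coefficient, so an error in either moves cL, while the saturation concentration moves it in proportion.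

With cJ at half the charge, cL is 43.6 mM, so capture takes J at 0.00480 s⁻¹, faster than the leak to E at 0.0026 s⁻¹. J is then pseudo-first-order with lifetime 2.25 min, and this lifetime of J at half charge is what we carry. The run is 1.78 lifetimes, and capture takes 64.8 % of what leaves J, so we commit to 53.9 % J.L. Doubling the saturation concentration (violet) gives a lifetime of 1.37 min and 74.5 %. Doubling the transfer coefficient (teal) gives 60.5 %, which is less, so we choose violet.

The forecast says 52 % (48 % to 56 %), violet and 73 % (69 % to 77 %), with the ground “Doubling csat doubles the L level outright”. The simulation gives 51.7 %, violet with a gain of 21 percentage points against 7 points for teal, and 73.1 % after violet.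

The reckoned lifetime 2.25 min is shorter than the run of 4.0 min, and at 4.00 min the flask holds J at 16.6 % beside the reckoned 16.9 %, with J.L at 51.7 % and E at 30.6 %. In the neighbour charged with 0.50 M of J, half of that charge gives a reckoned cL of 56.9 mM and a lifetime of 1.88 min, hence 11.9 % of J and 62.2 % of J.L, and at 4.00 min that flask holds 11.9 % of J and 60.0 % of J.L.

The constants used here are made up; no experiment stands behind them.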